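## Retrosynthetic overview
- The target comes from fluoride desilylation of its C9' silyl ether. Before that, the hydroquinone is unmasked from a dimethyl ether with Ce(IV) and then dithionite.
- Key disconnection, C9'–O: the (R)-silyl ether comes from a racemic C9' allyl sulfone by a Pd-catalysed dynamic kinetic C–O substitution. This step sets the only stereocentre.
- C8'–C9': the sulfone comes from the geranyl phenyl sulfone anion and a C8' allylic bromide.
- The bromide comes from E-selective allylic oxidation and Appel bromination of a geranyl arene. That arene comes from ortho-C-geranylation of 4-methoxy-2-methylphenol.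
- No ring is formed, because the arene is bought. All three E-alkenes come from geranyl bromide and are never broken.

Assumption: chain atoms are numbered C1' (benzylic CH2) to C16'. The (R,R)-ligand is taken as the one matched to the (R)-sulfone. The sense of induction of a new reaction must be checked on the first run, and the equally commercial (S,S)-antipode is used if it is reversed.

## Route

Step 1
Reactants: 1 geranyl bromide; 2 sodium benzenesulfinate
Product: 3 geranyl phenyl sulfone
Conditions: DMF, rt, 12 h
Reagents that add atoms: none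
Why: SN2 S-alkylation of the ambident sulfinate by a primary allylic bromide gives the sulfone with the E-alkene unchanged.

Step 2
Reactants: 4 4-methoxy-2-methylphenol; 1 geranyl bromide
Product: 6 1-geranyl-2,5-dimethoxy-3-methylbenzene, via ortho-geranyl phenol 5 (not isolated)
Conditions: NaH, PhMe, 0 °C → rt; then NaH, MeI, DMF, 0 °C → rt
Reagents that add atoms: iodomethane, CI
Why: In toluene the tight sodium phenoxide ion pair is C-alkylated at its only free ortho position (the para position is blocked by OMe), and adding DMF then allows Williamson O-methylation of the hindered phenol.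

Step 3
Reactants: 6 1-geranyl-2,5-dimethoxy-3-methylbenzene
Product: 7 (2E,6E)-8-(2,5-dimethoxy-3-methylphenyl)-2,6-dimethylocta-2,6-dien-1-ol
Conditions: SeO2 (0.1 equiv), salicylic acid (0.1 equiv), t-BuOOH (3 equiv), CH2Cl2, 0 °C → rt
Reagents that add atoms: tert-butyl hydroperoxide, CC(C)(C)OO (terminal O source, relayed through catalytic selenium dioxide, O=[Se]=O)
Why: Riley allylic oxidation (ene reaction followed by [2,3]-shift) picks the E-methyl of the most accessible, electron-rich terminal isopropylidene and fixes the C6'=C7' E-geometry.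

Step 4
Reactants: 7 (2E,6E)-8-(2,5-dimethoxy-3-methylphenyl)-2,6-dimethylocta-2,6-dien-1-ol
Product: 8 1-[(2E,6E)-8-bromo-3,7-dimethylocta-2,6-dienyl]-2,5-dimethoxy-3-methylbenzene
Conditions: CBr4, PPh3, CH2Cl2, 0 °C, used crude
Reagents that add atoms: carbon tetrabromide, BrC(Br)(Br)Br
Why: The Appel reaction turns the primary allylic alcohol into the bromide under neutral conditions without allylic transposition.

Step 5
Reactants: 3 geranyl phenyl sulfone; 8 1-[(2E,6E)-8-bromo-3,7-dimethylocta-2,6-dienyl]-2,5-dimethoxy-3-methylbenzene
Product: 10 rac-1-[(2E,6E,10E)-9-(phenylsulfonyl)-3,7,11,15-tetramethylhexadeca-2,6,10,14-tetraenyl]-2,5-dimethoxy-3-methylbenzene, via lithio sulfone 9 (not isolated)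
Conditions: 3, n-BuLi, THF–DMPU, −78 °C; then 8, −78 → −20 °C
Reagents that add atoms: none
Why: The sulfone-stabilised allyl anion alkylates at its α-carbon with retention of both alkene geometries (classical terpene sulfone coupling), and C9' is deliberately formed racemic here.

Step 6
Reactants: 10 rac-C9' allyl sulfone
Product: 11 (9'R)-tert-butyldimethylsilyl ether of the dimethoxyarene
Conditions: Pd2(dba)3·CHCl3 (2.5 mol %), (R,R)-DACH-phenyl Trost ligand (6 mol %), t-BuMe2SiOH (3 equiv), KOt-Bu (1.3 equiv), THF, 40 °C, Ar, halide-free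
Reagents that add atoms: tert-butyldimethylsilanol (acts as its potassium salt), CC(C)(C)[Si](C)(C)O
Why: Proposed new method: a dynamic kinetic asymmetric Tsuji–Trost C–O substitution of a racemising allyl sulfone; (i) the silanolate/silanol buffer exchanges the acidic C9'–H (pKa about 24) quickly, so the two enantiomers of 10 interconvert through a short-lived α-sulfonyl carbanion that keeps the E-alkene; (ii) the chiral Pd(0) complex ionises only the matched (R)-sulfone anti to sulfinate, which is the microscopic reverse of the highly enantioselective Pd-catalysed allylation of sulfinates, and the face and C10'=C11' geometry of the resulting π-allyl could leak only through an unfavourable tertiary σ-Pd species; (iii) the bulky silanolate attacks anti to Pd at the less hindered secondary terminus C9', so double inversion gives net retention and the R configuration; (iv) the silyl ether cannot re-ionise, so sulfinate return is only a degenerate path; the closest known reaction types are Pd-catalysed substitution of allyl sulfones by carbon nucleophiles, Pd-catalysed kinetic resolution and deracemisation of allylic esters with O- and S-nucleophiles, and silanolates or silanols as hydroxide surrogates in Ir- and Pd-allyl chemistry.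

Step 7
Reactants: 11 (9'R)-silyl ether dimethoxyarene
Product: 13 (9'R)-silyl ether hydroquinone, via quinone silyl ether 12 (not isolated)
Conditions: CAN (2.5 equiv), MeCN–H2O 4:1, 0 °C, 15 min; then Et2O extract shaken with aq Na2S2O4, rt, Ar
Reagents that add atoms: water, O
Why: In the Ce(IV) oxidative demethylation, water adds at both ipso carbons and methanol leaves, so both ring C–O bonds are renewed from water; the silyl ether shields the acid-labile allylic C9'–O bond from ionisation and racemisation, and dithionite then reduces quinone 12.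

Step 8
Reactants: 13 (9'R)-silyl ether hydroquinone
Product: 14 2-[(2E,6E,9R,10E)-9-hydroxy-3,7,11,15-tetramethylhexadeca-2,6,10,14-tetraenyl]-6-methylbenzene-1,4-diol (target)
Conditions: TBAF, AcOH (1:1), THF, 0 °C → rt, Ar
Reagents that add atoms: none
Why: Buffered fluoride desilylation cleaves only the Si–O bond, so the C9' configuration is untouched, and the buffer keeps the hydroquinone protonated and safe from air oxidation.

## Compound list
1 | geranyl bromide, (2E)-1-bromo-3,7-dimethylocta-2,6-diene | CC(C)=CCC/C(C)=C/CBr | starting material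
2 | sodium benzenesulfinate | [Na+].[O-]S(=O)c1ccccc1 | starting material
3 | geranyl phenyl sulfone | CC(C)=CCC/C(C)=C/CS(=O)(=O)c1ccccc1 | intermediate
4 | 4-methoxy-2-methylphenol | COc1ccc(O)c(C)c1 | starting material
5 | 2-[(2E)-geranyl]-4-methoxy-6-methylphenol (not isolated) | CC(C)=CCC/C(C)=C/Cc1cc(OC)cc(C)c1O | intermediate
6 | 1-[(2E)-geranyl]-2,5-dimethoxy-3-methylbenzene | CC(C)=CCC/C(C)=C/Cc1cc(OC)cc(C)c1OC | intermediate
7 | (2E,6E)-8-(2,5-dimethoxy-3-methylphenyl)-2,6-dimethylocta-2,6-dien-1-ol | OC/C(C)=C/CC/C(C)=C/Cc1cc(OC)cc(C)c1OC | intermediate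
8 | 1-[(2E,6E)-8-bromo-3,7-dimethylocta-2,6-dienyl]-2,5-dimethoxy-3-methylbenzene | BrC/C(C)=C/CC/C(C)=C/Cc1cc(OC)cc(C)c1OC | intermediate
9 | α-lithio geranyl phenyl sulfone (not isolated) | CC(C)=CCC/C(C)=C/[CH-]S(=O)(=O)c1ccccc1.[Li+] | intermediate
10 | racemic C9' phenyl sulfone of the (2E,6E,10E)-tetraenyl dimethoxyarene | CC(C)=CCC/C(C)=C/C(C/C(C)=C/CC/C(C)=C/Cc1cc(OC)cc(C)c1OC)S(=O)(=O)c1ccccc1 | intermediate
11 | (9'R)-TBS ether, dimethoxyarene | CC(C)=CCC/C(C)=C/[C@H](O[Si](C)(C)C(C)(C)C)C/C(C)=C/CC/C(C)=C/Cc1cc(OC)cc(C)c1OC | intermediate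
12 | (9'R)-TBS ether, 2-methyl-6-alkyl-1,4-benzoquinone (not isolated) | CC(C)=CCC/C(C)=C/[C@H](O[Si](C)(C)C(C)(C)C)C/C(C)=C/CC/C(C)=C/CC1=CC(=O)C=C(C)C1=O | intermediate
13 | (9'R)-TBS ether, hydroquinone | CC(C)=CCC/C(C)=C/[C@H](O[Si](C)(C)C(C)(C)C)C/C(C)=C/CC/C(C)=C/Cc1cc(O)cc(C)c1O | intermediate
14 | 2-[(2E,6E,9R,10E)-9-hydroxy-3,7,11,15-tetramethylhexadeca-2,6,10,14-tetraenyl]-6-methylbenzene-1,4-diol | CC(C)=CCC/C(C)=C/[C@H](O)C/C(C)=C/CC/C(C)=C/Cc1cc(O)cc(C)c1O | target

## Step count and risks
Total steps: 8. Longest linear sequence: 7 (steps 2 to 8). Step 1 is a one-step side branch.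

**Step 6 (the new reaction).**
- Risks: poor discrimination between the sulfone enantiomers, silanolate attack at the tertiary terminus C11', or elimination to the C8'=C9' triene.
- The fallback uses known chemistry. It sets out from 10 and comes back at 11.
- 10 is deprotonated with n-BuLi in THF at −78 °C to the lithio sulfone F1.
- F1 is oxidised with bis(trimethylsilyl) peroxide to the C9' enone F2 (oxidative desulfonylation).
- (R)-BINAL-H in THF at −100 to −78 °C tells the alkenyl flank from the alkyl flank and gives the (R)-allylic alcohol F3.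
- TBSCl and imidazole in DMF convert F3 into 11.

**Step 2 (C-alkylation).**
- Risks: O-alkylation instead of C-alkylation, dienone formation at the methyl-bearing ortho carbon, and a hard separation after the one-pot methylation.
- The fallback sets out from 4 and comes back at 6.
- NBS in MeCN at 0 °C brominates ortho to the hydroxyl to give the bromophenol F4.
- MeI and K2CO3 in acetone give the bromo dimethyl ether F5.
- n-BuLi in THF at −78 °C gives the aryllithium F6, which is allylated with 1 (catalytic CuBr·SMe2) to 6.

**Step 7 (acidic Ce(IV) oxidation).**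
- Risks: loss of the silyl group followed by ionisation of the allylic carbinol, or damage to the polyene.
- The fallback sets out from 11 and comes back at 12.
- Anodic oxidation (Pt anode, KOH/MeOH, 0 °C) works under basic conditions at the low potential of the dimethoxyarene and gives the quinone bis(dimethyl ketal) F7.
- Dilute oxalic acid in aqueous THF hydrolyses F7 to quinone 12, which is reduced with dithionite as in step 7.

## Further compounds
F1 | step 6 | α-lithio derivative of sulfone 10 | CC(C)=CCC/C(C)=C/[C-](C/C(C)=C/CC/C(C)=C/Cc1cc(OC)cc(C)c1OC)S(=O)(=O)c1ccccc1.[Li+]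
F2 | step 6 | (2E,6E,10E)-C9' enone of the dimethoxyarene | CC(C)=CCC/C(C)=C/C(=O)C/C(C)=C/CC/C(C)=C/Cc1cc(OC)cc(C)c1OC
F3 | step 6 | (9'R)-allylic alcohol of the dimethoxyarene | CC(C)=CCC/C(C)=C/[C@H](O)C/C(C)=C/CC/C(C)=C/Cc1cc(OC)cc(C)c1OC
F4 | step 2 | 2-bromo-4-methoxy-6-methylphenol | COc1cc(C)c(O)c(Br)c1
F5 | step 2 | 1-bromo-2,5-dimethoxy-3-methylbenzene | COc1cc(C)c(OC)c(Br)c1
F6 | step 2 | 2,5-dimethoxy-3-methylphenyllithium | COc1cc(C)c(OC)c([Li])c1
F7 | step 7 | (9'R)-TBS ether, quinone bis(dimethyl ketal) | CC(C)=CCC/C(C)=C/[C@H](O[Si](C)(C)C(C)(C)C)C/C(C)=C/CC/C(C)=C/CC1=CC(OC)(OC)C=C(C)C1(OC)OC
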